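**Retrosynthetic overview**

1. The target is methyl shikimate acylated on O3 and O5 by the same (E)-3-methylpent-2-enoic acid (ring numbering: C1 = ester-bearing alkene carbon, C2 = alkene CH, C3–C5 = oxygenated carbons, C6 = CH2). Its free C4–OH is traced back to a C4 acetate (selective methanolysis) and this to a C4 acetyl group (Baeyer–Villiger, retention).
2. Key disconnection: retro-Diels–Alder of the only ring across C3–C4 and C5–C6, giving the dienol ester C3(OCOR)=C2–C1(CO2Me)=C6H2 and the E-enone CH3CO–C4H=C5H–OCOR. Each partner already carries one of the two identical enoate esters.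
3. Enabling feature: in the cyclohexene the C1=C2 double bond lies between C6H2 and the allylic, oxygen-bearing C3 (a 1-acyloxy-3-methoxycarbonylbutadiene retron). C4 and C5 are adjacent, trans-substituted sp3 carbons that map onto an E-alkene; its acetyl group activates it, fixes the regiochemistry and later becomes the C4 oxygen.
4. One catalytic asymmetric cycloaddition sets C3, C4 and C5 together (catalyst: face; endo rule: C3/C4 cis; alkene geometry: C4/C5 trans). The carbocycle is the only ring and is closed in that step.
5. Building blocks: the diene from methyl (E)-2-methyl-4-oxobut-2-enoate (Wittig, acetal hydrolysis, O-acylation of its dienolate); the dienophile from the acid and but-3-yn-2-one.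

Key step: step 6

Assumption: (E)-3-methylpent-2-enoic acid is bought as the pure E acid, and the oxazaborolidinium catalyst is chosen as the enantiomer that exposes the required enone face; both mirror images are equally accessible.

**Step 1**
Reactants: 1 methyl 2-(triphenylphosphoranylidene)propanoate; 2 2,2-dimethoxyacetaldehyde (60% aqueous solution)
Product: 3 methyl (E)-4,4-dimethoxy-2-methylbut-2-enoate
Conditions: CH2Cl2, rt
Reagents that add atoms: none
Why: Wittig olefination with a stabilised ylide should give the E-trisubstituted enoate, the aldehyde being the only electrophile and the acetal inert.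

**Step 2**
Reactants: 3 methyl (E)-4,4-dimethoxy-2-methylbut-2-enoate
Product: 4 methyl (E)-2-methyl-4-oxobut-2-enoate
Conditions: 1 M aq. HCl, THF, rt
Reagents that add atoms: water, O
Why: Acid-catalysed acetal hydrolysis unmasks the aldehyde while the conjugated methyl ester is stable to dilute acid, and either alkene geometry of the enal would serve in step 4.

**Step 3**
Reactants: 5 (E)-3-methylpent-2-enoic acid
Product: 6 (E)-3-methylpent-2-enoyl chloride
Conditions: (COCl)2, cat. HCONMe2, CH2Cl2, 0 °C → rt
Reagents that add atoms: oxalyl chloride, ClC(=O)C(=O)Cl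
Why: Acid chloride formation through the chloroiminium (Vilsmeier-type) activation runs without base, so the conjugated E-alkene should neither migrate nor isomerise.

**Step 4**
Reactants: 4 methyl (E)-2-methyl-4-oxobut-2-enoate; 6 (E)-3-methylpent-2-enoyl chloride
Product: 8 methyl (3E)-2-methylidene-4-{[(2E)-3-methylpent-2-enoyl]oxy}but-3-enoate, via potassium dienolate 7 (not isolated)
Conditions: KOtBu, THF, −78 °C; then 6, −78 → 0 °C; used at once as a cold solution
Reagents that add atoms: none
Why: γ-Deprotonation of the s-trans enal gives the potassium (1E)-dienolate, whose hard oxygen is acylated by the acid chloride (O-acylation of an aldehyde dienolate), so the 1E dienol ester should result, and any 1Z isomer cannot reach the s-cis conformation and stays a bystander in step 6.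

**Step 5**
Reactants: 5 (E)-3-methylpent-2-enoic acid; 9 but-3-yn-2-one
Product: 10 (1E)-3-oxobut-1-en-1-yl (2E)-3-methylpent-2-enoate
Conditions: cat. N-methylmorpholine, CH2Cl2, 0 °C → rt
Reagents that add atoms: none
Why: Tertiary-amine-catalysed conjugate addition of a carboxylic acid to an ynone should give the thermodynamically preferred E-β-acyloxy enone without touching the enoate alkene.

**Step 6**
Reactants: 8 methyl (3E)-2-methylidene-4-{[(2E)-3-methylpent-2-enoyl]oxy}but-3-enoate; 10 (1E)-3-oxobut-1-en-1-yl (2E)-3-methylpent-2-enoate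
Product: 11 methyl (3R,4S,5R)-4-acetyl-3,5-bis{[(2E)-3-methylpent-2-enoyl]oxy}cyclohex-1-ene-1-carboxylate
Conditions: 10 (1.5 equiv), 20 mol% 3,3-diphenyl-1-(2-methylphenyl)tetrahydro-1H,3H-pyrrolo[1,2-c][1,3,2]oxazaborole (the enantiomer that leads to the 3R,4S,5R adduct) activated with HN(SO2CF3)2, CH2Cl2, −40 → −20 °C, slow addition of 8
Reagents that add atoms: none
Why: Enantioselective Diels–Alder reaction: the N-protonated oxazaborolidine binds the ketone oxygen of 10 and lowers its LUMO, and the s-cis (1E)-diene 8 adds in a concerted, asynchronous, suprafacial [4+2] cycloaddition that forms C3–C4 and C5–C6 and closes the six-membered carbocycle in one intermolecular event (closest known type: oxazaborolidinium-catalysed cycloadditions of acyclic enones with 1-oxygenated butadienes). Regiochemistry is doubly secured, because the acyloxy donor on C3 and the ester on C1 both place the largest HOMO coefficient on C6, which bonds to the enone β-carbon C5, so the acetyl-bearing C4 bonds to C3. The acetyl group sits endo under the diene in the Lewis-acid-bound transition state, which puts it cis to the outside acyloxy group of the E-diene (C3/C4 cis), and the E geometry of 10 is carried over as the C4/C5 trans relationship. The absolute configuration is set by the catalyst, whose aryl group shields one face of the bound enone so that the diene adds to the Re face at C4 and C5 (3R,4S,5R). The step also needs cross-cycloaddition to win over dimerisation of the ester-substituted diene, which slow addition of 8 to an excess of selectively activated 10 at low temperature should secure.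

**Step 7**
Reactants: 11 methyl (3R,4S,5R)-4-acetyl-3,5-bis{[(2E)-3-methylpent-2-enoyl]oxy}cyclohex-1-ene-1-carboxylate
Product: 12 methyl (3R,4S,5R)-4-acetoxy-3,5-bis{[(2E)-3-methylpent-2-enoyl]oxy}cyclohex-1-ene-1-carboxylate
Conditions: mCPBA, CH2Cl2, 0 °C → rt
Reagents that add atoms: 3-chloroperoxybenzoic acid, OOC(=O)c1cccc(Cl)c1
Why: Baeyer–Villiger oxidation, in which the secondary ring carbon C4 migrates in preference to methyl and with retention of configuration, while the three ester-conjugated alkenes are too electron-poor to be epoxidised at a competitive rate.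

**Step 8**
Reactants: 12 methyl (3R,4S,5R)-4-acetoxy-3,5-bis{[(2E)-3-methylpent-2-enoyl]oxy}cyclohex-1-ene-1-carboxylate
Product: 13 methyl (3R,4S,5R)-4-hydroxy-3,5-bis{[(2E)-3-methylpent-2-enoyl]oxy}cyclohex-1-ene-1-carboxylate
Conditions: HCl (1.25 M in MeOH), 0 °C → rt, stopped when 12 is consumed
Reagents that add atoms: none
Why: Acid-catalysed transesterification (methanolysis) should cleave the unhindered, non-conjugated acetate much faster than the two β,β-disubstituted conjugated enoates, the methyl ester exchanges degenerately, and the acidic medium avoids base-mediated acyl migration and leaves C3–C5 untouched.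

**Compound list**

1 | methyl 2-(triphenylphosphoranylidene)propanoate | COC(=O)C(C)=P(c1ccccc1)(c1ccccc1)c1ccccc1 | starting material
2 | 2,2-dimethoxyacetaldehyde | COC(OC)C=O | starting material
3 | methyl (E)-4,4-dimethoxy-2-methylbut-2-enoate | COC(=O)/C(C)=C/C(OC)OC | intermediate
4 | methyl (E)-2-methyl-4-oxobut-2-enoate | COC(=O)/C(C)=C/C=O | intermediate
5 | (E)-3-methylpent-2-enoic acid | CC/C(C)=C/C(=O)O | starting material
6 | (E)-3-methylpent-2-enoyl chloride | CC/C(C)=C/C(=O)Cl | intermediate
7 | potassium (1E)-3-(methoxycarbonyl)buta-1,3-dien-1-olate | [K+].[O-]/C=C/C(=C)C(=O)OC | intermediate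
8 | methyl (3E)-2-methylidene-4-{[(2E)-3-methylpent-2-enoyl]oxy}but-3-enoate | CC/C(C)=C/C(=O)O/C=C/C(=C)C(=O)OC | intermediate
9 | but-3-yn-2-one | CC(=O)C#C | starting material
10 | (1E)-3-oxobut-1-en-1-yl (2E)-3-methylpent-2-enoate | CC/C(C)=C/C(=O)O/C=C/C(C)=O | intermediate
11 | methyl (3R,4S,5R)-4-acetyl-3,5-bis{[(2E)-3-methylpent-2-enoyl]oxy}cyclohex-1-ene-1-carboxylate | CC/C(C)=C/C(=O)O[C@@H]1C=C(C(=O)OC)C[C@@H](OC(=O)/C=C(\C)CC)[C@@H]1C(C)=O | intermediate
12 | methyl (3R,4S,5R)-4-acetoxy-3,5-bis{[(2E)-3-methylpent-2-enoyl]oxy}cyclohex-1-ene-1-carboxylate | CC/C(C)=C/C(=O)O[C@@H]1C=C(C(=O)OC)C[C@@H](OC(=O)/C=C(\C)CC)[C@@H]1OC(C)=O | intermediate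
13 | methyl (3R,4S,5R)-4-hydroxy-3,5-bis{[(2E)-3-methylpent-2-enoyl]oxy}cyclohex-1-ene-1-carboxylate | CC/C(C)=C/C(=O)O[C@@H]1C=C(C(=O)OC)C[C@@H](OC(=O)/C=C(\C)CC)[C@@H]1O | target

**Step count**

Total steps: 8. Longest linear sequence: 6 (steps 1, 2, 4, 6, 7, 8).

**Steps most likely to fail**

Step 6. The cycloaddition may be too slow at the temperature the catalyst needs, so that dimerisation of the diene, loss of an acyloxy group from the β-acyloxy ketone or poor facial selectivity take over. The fallback raises the donor strength of the diene and esterifies O3 afterwards, using the known catalysed cycloadditions of 1-silyloxybutadienes. It sets out from 4: tBuMe2SiOSO2CF3 and Et3N in CH2Cl2 at −78 °C should give methyl (3E)-4-[(tert-butyldimethylsilyl)oxy]-2-methylidenebut-3-enoate F1. Cycloaddition of this diene with 10 under the conditions of step 6 should give methyl (3R,4S,5R)-4-acetyl-3-[(tert-butyldimethylsilyl)oxy]-5-{[(2E)-3-methylpent-2-enoyl]oxy}cyclohex-1-ene-1-carboxylate F2. mCPBA should turn the acetyl group into the acetate, methyl (3R,4S,5R)-4-acetoxy-3-[(tert-butyldimethylsilyl)oxy]-5-{[(2E)-3-methylpent-2-enoyl]oxy}cyclohex-1-ene-1-carboxylate F3. HF·pyridine in THF should free O3 to give methyl (3R,4R,5R)-4-acetoxy-3-hydroxy-5-{[(2E)-3-methylpent-2-enoyl]oxy}cyclohex-1-ene-1-carboxylate F4 (same spatial arrangement; the C4 descriptor changes only through the priority rules). Acylation of this alcohol with 6 (pyridine, CH2Cl2, 0 °C) comes back to the route at 12.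

Step 7. Migration of the electron-poor C4 centre may be slow, so that epoxidation of the conjugated alkenes or elimination of an acyloxy group β to the ketone competes. The fallback builds and oxidises the ring with alkene-free placeholder esters, which allows CF3CO3H, and brings in the enoates afterwards. It sets out from 4 and 9. The potassium dienolate 7 (from 4 with KOtBu, THF, −78 °C) and ClCH2COCl should give methyl (3E)-4-[(chloroacetyl)oxy]-2-methylidenebut-3-enoate F5. Chloroacetic acid and 9 with catalytic N-methylmorpholine should give (1E)-3-oxobut-1-en-1-yl chloroacetate F6. Their cycloaddition under the conditions of step 6 should give methyl (3R,4S,5R)-4-acetyl-3,5-bis[(chloroacetyl)oxy]cyclohex-1-ene-1-carboxylate F7. CF3CO3H with Na2HPO4 in CH2Cl2 at 0 °C should give methyl (3R,4S,5R)-4-acetoxy-3,5-bis[(chloroacetyl)oxy]cyclohex-1-ene-1-carboxylate F8. Thiourea and NaHCO3 in EtOH should remove both chloroacetates to give methyl (3R,4S,5R)-4-acetoxy-3,5-dihydroxycyclohex-1-ene-1-carboxylate F9. Acylation of both hydroxyl groups with 6 (2.2 equiv, pyridine, cat. 4-(dimethylamino)pyridine, CH2Cl2) comes back to the route at 12.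

Step 4. Acylation on carbon, attack of the alkoxide base on the acid chloride, formation of 1E/1Z mixtures and Diels–Alder dimerisation of the diene during isolation may erode the supply of diene. The fallback separates enolisation from acylation through an isolable silyl dienol ether. It sets out from 4: Me3SiCl, Et3N and NaI in MeCN should give methyl (3E)-2-methylidene-4-[(trimethylsilyl)oxy]but-3-enoate F10, which is purified by distillation to the 1E isomer. KOtBu in THF at −78 °C then cleaves its O–Si bond to the alcohol-free potassium dienolate 7, and acylation with 6 comes back to the route at 8, used directly in step 6.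

**Further compounds**

F1 | step 6 | methyl (3E)-4-[(tert-butyldimethylsilyl)oxy]-2-methylidenebut-3-enoate | COC(=O)C(=C)/C=C/O[Si](C)(C)C(C)(C)C
F2 | step 6 | methyl (3R,4S,5R)-4-acetyl-3-[(tert-butyldimethylsilyl)oxy]-5-{[(2E)-3-methylpent-2-enoyl]oxy}cyclohex-1-ene-1-carboxylate | CC(C)(C)[Si](C)(C)O[C@@H]1C=C(C(=O)OC)C[C@@H](OC(=O)/C=C(\C)CC)[C@@H]1C(C)=O
F3 | step 6 | methyl (3R,4S,5R)-4-acetoxy-3-[(tert-butyldimethylsilyl)oxy]-5-{[(2E)-3-methylpent-2-enoyl]oxy}cyclohex-1-ene-1-carboxylate | CC(C)(C)[Si](C)(C)O[C@@H]1C=C(C(=O)OC)C[C@@H](OC(=O)/C=C(\C)CC)[C@@H]1OC(C)=O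
F4 | step 6 | methyl (3R,4R,5R)-4-acetoxy-3-hydroxy-5-{[(2E)-3-methylpent-2-enoyl]oxy}cyclohex-1-ene-1-carboxylate | O[C@@H]1C=C(C(=O)OC)C[C@@H](OC(=O)/C=C(\C)CC)[C@@H]1OC(C)=O
F5 | step 7 | methyl (3E)-4-[(chloroacetyl)oxy]-2-methylidenebut-3-enoate | COC(=O)C(=C)/C=C/OC(=O)CCl
F6 | step 7 | (1E)-3-oxobut-1-en-1-yl chloroacetate | CC(=O)/C=C/OC(=O)CCl
F7 | step 7 | methyl (3R,4S,5R)-4-acetyl-3,5-bis[(chloroacetyl)oxy]cyclohex-1-ene-1-carboxylate | ClCC(=O)O[C@@H]1C=C(C(=O)OC)C[C@@H](OC(=O)CCl)[C@@H]1C(C)=O
F8 | step 7 | methyl (3R,4S,5R)-4-acetoxy-3,5-bis[(chloroacetyl)oxy]cyclohex-1-ene-1-carboxylate | ClCC(=O)O[C@@H]1C=C(C(=O)OC)C[C@@H](OC(=O)CCl)[C@@H]1OC(C)=O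
F9 | step 7 | methyl (3R,4S,5R)-4-acetoxy-3,5-dihydroxycyclohex-1-ene-1-carboxylate | O[C@@H]1C=C(C(=O)OC)C[C@@H](O)[C@@H]1OC(C)=O
F10 | step 4 | methyl (3E)-2-methylidene-4-[(trimethylsilyl)oxy]but-3-enoate | COC(=O)C(=C)/C=C/O[Si](C)(C)C
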